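Cuts, in retrosynthetic order: the O6–acyl ester; C11–C12 (from CO) and C11≡C13 (one-carbon homologation of a C11 aldehyde); C6–O and C5–H (hydroboration of a Δ5 alkene); C4=C15 (made from the C4 methyl through a C4 selenide); last, C9–C10.
Enabling feature: in ring A the oxygens on C1 and C3, C15 on C4 and the C14 methyl on C10 form the pattern of a 4,6-dimethylresorcinol whose C5 carries the C6–C9 chain. C4 and C10 are homotopic, so joining C9 to one of them creates the quaternary centre, ring B and the non-aromatic 1,3-dione in one step.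
Forward order: ring A is bought as a benzoate and methylated twice. C7–C9 and C11 are attached by ylide alkylation and Wittig olefination. Ring B then closes by palladium-catalysed allylic dearomatisation, ring A is reduced, ring B is oxygenated and the two acrylate units are finished.
Stereochemistry: C10 comes from the chiral bisphosphine on palladium. All other centres are relayed from the axial C14 methyl: C7 (hydrogenation, equatorial ester), C1 and C3 (hydride from the α face), C5 and C6 (syn hydroboration from the α face).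

Key step: step 10

Numbering: eudesmane locants are used for all bicyclic compounds (C14 = methyl on C10, C15 = carbon on C4, C11 on C7; β = face of C14). TBS = tert-butyldimethylsilyl, TMS = trimethylsilyl.
Assumption: the route is written for the ligand enantiomer that gives the 10R product. The sense of induction must be checked on the first run.

Step 1
Reactants: 1 methyl 3,5-dihydroxybenzoate
Product: 2 methyl 3,5-bis(TBSO)benzoate
Conditions: TBSCl, imidazole, DMF, rt
Reagents that add atoms: tert-butyldimethylsilyl chloride CC(C)(C)[Si](C)(C)Cl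
Why: Silyl ether formation masks both phenols with groups that survive organozinc, hydride and ylide chemistry and that fluoride can later remove without touching an allylic carbonate.

Step 2
Reactants: 2 methyl 3,5-bis(TBSO)benzoate
Product: 3 methyl 2,6-dibromo-3,5-bis(TBSO)benzoate
Conditions: NBS (2.1 equiv), MeCN, 0 °C to rt
Reagents that add atoms: N-bromosuccinimide O=C1CCC(=O)N1Br
Why: Electrophilic aromatic bromination goes to C2 and C6, each para to one and ortho to the other silyloxy group, because the position between the two bulky silyl ethers is shielded.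

Step 3
Reactants: 3 methyl 2,6-dibromo-3,5-bis(TBSO)benzoate
Product: 4 methyl 3,5-bis(TBSO)-2,6-dimethylbenzoate
Conditions: Me2Zn, Pd(dppf)Cl2 (5 mol %), 1,4-dioxane, 90 °C
Reagents that add atoms: dimethylzinc C[Zn]C
Why: A double Negishi coupling replaces both bromides by methyl (future C14 and C15) and tolerates the ester and the aryl silyl ethers.

Step 4
Reactants: 4 methyl 3,5-bis(TBSO)-2,6-dimethylbenzoate
Product: 5 [3,5-bis(TBSO)-2,6-dimethylphenyl]methanol
Conditions: DIBAL-H (3 equiv), toluene, 0 °C to rt; potassium sodium tartrate work-up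
Reagents that add atoms: none
Why: Hydride reduction of the benzoate to the benzylic alcohol (future C6) also works on di-ortho-substituted esters and leaves aryl silyl ethers intact.

Step 5
Reactants: 5 [3,5-bis(TBSO)-2,6-dimethylphenyl]methanol
Product: 6 3,5-bis(TBSO)-2,6-dimethylbenzyl bromide
Conditions: CBr4, PPh3, CH2Cl2, 0 °C
Reagents that add atoms: tetrabromomethane BrC(Br)(Br)Br
Why: The Appel reaction turns the benzylic alcohol into the bromide under neutral conditions.

Step 6
Reactants: 6 3,5-bis(TBSO)-2,6-dimethylbenzyl bromide; 7 methyl (triphenylphosphoranylidene)acetate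
Product: 9 methyl 3-[3,5-bis(TBSO)-2,6-dimethylphenyl]-2-(triphenylphosphoranylidene)propanoate, via alkylated phosphonium bromide 8 (not isolated)
Conditions: 7 (2.1 equiv), toluene, 90 °C
Reagents that add atoms: none
Why: C-alkylation of the stabilised ylide by the benzylic bromide forms C6–C7, and transylidation by the second equivalent of 7 gives the α-substituted ylide.

Step 7
Reactants: 10 allyl methyl carbonate
Product: 12 2-oxoethyl methyl carbonate, via secondary ozonide 11 (not isolated)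
Conditions: O3, CH2Cl2, −78 °C; then Me2S, −78 °C to rt
Reagents that add atoms: ozone [O-][O+]=O
Why: Ozonolysis with reductive work-up cleaves the terminal alkene and gives the C8–C9 aldehyde with the carbonate leaving group already in place.

Step 8
Reactants: 9 methyl 3-[3,5-bis(TBSO)-2,6-dimethylphenyl]-2-(triphenylphosphoranylidene)propanoate; 12 2-oxoethyl methyl carbonate
Product: 13 methyl (E)-2-{[3,5-bis(TBSO)-2,6-dimethylphenyl]methyl}-4-(methoxycarbonyloxy)but-2-enoate
Conditions: toluene, 80 °C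
Reagents that add atoms: none
Why: Wittig olefination with an α-substituted stabilised ylide is E-selective and base-free, which places C9 cis to C6 as the ring closure requires.

Step 9
Reactants: 13 methyl (E)-2-{[3,5-bis(TBSO)-2,6-dimethylphenyl]methyl}-4-(methoxycarbonyloxy)but-2-enoate
Product: 14 methyl (E)-2-[(3,5-dihydroxy-2,6-dimethylphenyl)methyl]-4-(methoxycarbonyloxy)but-2-enoate
Conditions: KHF2, MeOH, rt to 40 °C
Reagents that add atoms: none
Why: Bifluoride cleaves aryl silyl ethers under nearly neutral conditions, so the carbonate and the enoate persist and the symmetric free resorcinol is released.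

Step 10
Reactants: 14 methyl (E)-2-[(3,5-dihydroxy-2,6-dimethylphenyl)methyl]-4-(methoxycarbonyloxy)but-2-enoate
Product: 15 methyl (10R)-1,3-dioxo-12,13-dinoreudesma-4,7-dien-11-oate (enolised 1,3-dione)
Conditions: Pd2(dba)3·CHCl3 (2.5 mol %), trans-N,N'-bis[2-(diphenylphosphino)benzoyl]cyclohexane-1,2-diamine (7.5 mol %, enantiomer giving the 10R product), CH2Cl2 (0.01 M), rt
Reagents that add atoms: none
Why: Proposed new method: zerovalent palladium ionises the allylic carbonate (CO2 and methoxide leave, and the methoxide deprotonates the resorcinol) to an η3-allyl complex over C7–C8–C9, and the resorcinolate attacks the primary terminus C9, anti to the metal, through the methyl-bearing carbon next to the benzylic arm, so that C9–C10 forms and ring A is left as a non-aromatic 1,3-dione. The closest known reactions are the palladium- and iridium-catalysed intramolecular asymmetric allylic dearomatisations of phenols (Tsuji–Trost type) and the base-induced C-alkylation of phenolates to cyclohexadienones; new here are the resorcinol nucleophile, the fused rather than spiro outcome and the desymmetrisation. Ring B closes in a six-membered mode that is endo with respect to the allyl unit (C7, C8 and C9 all become ring members), which needs C6 in the anti position of the allyl, as the E-enoate of 14 provides, and any syn–anti isomer cannot cyclise and can only equilibrate back. The one new stereocentre, C10, is set by the chiral pocket of the twofold-symmetric bisphosphine, which must tell apart the enantiotopic faces at that carbon of the flat arene, since the substrate has no bias of its own. Regioselectivity is secured by the substrate: attack at C7 would give a cyclobutane, the ester on C7 sends nucleophiles to the remote terminus, O-alkylation would need an eight-membered ring, C2 cannot reach the allyl, and the two methyl groups block rearomatisation. High dilution holds back intermolecular O-allylation.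

Step 11
Reactants: 15 methyl (10R)-1,3-dioxo-12,13-dinoreudesma-4,7-dien-11-oate
Product: 16 methyl 1,3-dioxo-7αH-12,13-dinoreudesm-4-en-11-oate (7β-ester)
Conditions: H2 (1 atm), 10% Pd/C, EtOAc, rt
Reagents that add atoms: none
Why: Heterogeneous hydrogenation of the trisubstituted enoate adds hydrogen from the α face, away from the axial C14 methyl; the resulting equatorial 7β-ester is also the thermodynamic epimer at this ester α-carbon, and the tetrasubstituted, enolised Δ4 unit is left untouched.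

Step 12
Reactants: 16 methyl 1,3-dioxo-7αH-12,13-dinoreudesm-4-en-11-oate
Product: 17 methyl 3-methoxy-1-oxo-7αH-12,13-dinoreudesma-2,4-dien-11-oate
Conditions: MeOH, HC(OMe)3, TsOH·H2O (cat.), rt
Reagents that add atoms: methanol CO
Why: Acid-catalysed vinylogous esterification adds methanol to the C3 carbonyl, because C1 is shielded on both faces by quaternary C10 (as with 4,4-disubstituted cyclohexane-1,3-diones), and the equilibrating conditions allow any other isomer to be recycled.

Step 13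
Reactants: 17 methyl 3-methoxy-1-oxo-7αH-12,13-dinoreudesma-2,4-dien-11-oate
Product: 18 3-methoxy-7αH-12,13-dinoreudesma-2,4-diene-1β,11-diol
Conditions: DIBAL-H (5 equiv), CH2Cl2, −78 to −20 °C; potassium sodium tartrate work-up
Reagents that add atoms: none
Why: DIBAL-H reduces the ester to the C11 alcohol and the vinylogous ester carbonyl in 1,2 fashion, with hydride reaching C1 from the α face, anti to the neighbouring axial C14 methyl, as in angularly methylated 1-decalones, to give the 1β-alcohol.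

Step 14
Reactants: 18 3-methoxy-7αH-12,13-dinoreudesma-2,4-diene-1β,11-diol
Product: 19 1β,11-bis(TBSO)-3-methoxy-7αH-12,13-dinoreudesma-2,4-diene
Conditions: TBSOTf (2.5 equiv), 2,6-lutidine, CH2Cl2, −78 to 0 °C
Reagents that add atoms: tert-butyldimethylsilyl triflate CC(C)(C)[Si](C)(C)OS(=O)(=O)C(F)(F)F
Why: Silylation under buffered conditions caps both alcohols, which makes the C1 oxygen a poor leaving group before the enol ether is exposed to acid.

Step 15
Reactants: 19 1β,11-bis(TBSO)-3-methoxy-7αH-12,13-dinoreudesma-2,4-diene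
Product: 20 1β,11-bis(TBSO)-7αH-12,13-dinoreudesm-4-en-3-one
Conditions: oxalic acid (cat.), THF–H2O, 0 °C
Reagents that add atoms: water O
Why: Enol ether hydrolysis starts by protonation at C2 to an oxocarbenium ion conjugated with Δ4 and is much faster than silyl ether cleavage or loss of the β-silyloxy group, so the 4-en-3-one is released with C1–O intact.

Step 16
Reactants: 20 1β,11-bis(TBSO)-7αH-12,13-dinoreudesm-4-en-3-one
Product: 21 1β,11-bis(TBSO)-3-(TMSO)-7αH-12,13-dinoreudesma-3,5-diene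
Conditions: TMSOTf, Et3N, CH2Cl2, 0 °C
Reagents that add atoms: trimethylsilyl triflate C[Si](C)(C)OS(=O)(=O)C(F)(F)F
Why: Soft enolisation of a 4-en-3-one gives the thermodynamic heteroannular 3,5-dienol silyl ether by loss of a C6 proton and avoids a free C2 enolate that could expel the C1 silyloxy group.

Step 17
Reactants: 21 1β,11-bis(TBSO)-3-(TMSO)-7αH-12,13-dinoreudesma-3,5-diene
Product: 24 1β,11-bis(TBSO)-4α-(phenylseleno)-7αH-12,13-dinoreudesm-5-en-3β-ol, via lithium 3,5-dienolate 22 (not isolated), via 4α-phenylseleno 5-en-3-one 23 (not isolated)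
Conditions: MeLi, THF, 0 °C; PhSeBr (1.0 equiv), −78 °C; LiAlH4, −78 to −20 °C
Reagents that add atoms: benzeneselenenyl bromide Br[Se]c1ccccc1
Why: Cleaving the silyl enol ether with MeLi gives the regiodefined extended enolate, which is selenenylated at its α-carbon C4 from the α face (the β face is covered by C14) with the alkene moving to Δ5, and the labile α-seleno ketone is reduced in the same flask by axial hydride attack from the α face to the equatorial 3β-alcohol, as known for 4,4-disubstituted 5-en-3-ones.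

Step 18
Reactants: 24 1β,11-bis(TBSO)-4α-(phenylseleno)-7αH-12,13-dinoreudesm-5-en-3β-ol
Product: 25 1β,3β,11-tris(TBSO)-4α-(phenylseleno)-7αH-12,13-dinoreudesm-5-ene
Conditions: TBSOTf, 2,6-lutidine, CH2Cl2, 0 °C
Reagents that add atoms: tert-butyldimethylsilyl triflate CC(C)(C)[Si](C)(C)OS(=O)(=O)C(F)(F)F
Why: The silyl triflate is reactive enough to silylate the hindered secondary alcohol next to quaternary C4, so that O6 will later be the only free hydroxyl.

Step 19
Reactants: 25 1β,3β,11-tris(TBSO)-4α-(phenylseleno)-7αH-12,13-dinoreudesm-5-ene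
Product: 28 1β,3β,11-tris(TBSO)-5αH,7αH-12,13-dinoreudesm-4(15)-en-6α-ol, via 6α-borane 26 (not isolated), via 6α-hydroxy selenoxide 27 (not isolated)
Conditions: BH3·THF, THF, 0 °C to rt; then 30% H2O2, aq NaOH, 0 °C to rt
Reagents that add atoms: hydrogen peroxide OO
Why: In the hydroboration–oxidation, borane adds syn from the α face (both axial methyls, C14 and C15, cover the β face) with boron on the less substituted C6, setting 5α-H and 6α-OH as in 4,4-dimethyl 5-ene steroids, while the peroxide also oxidises the selenide, and the selenoxide eliminates syn towards the freely rotating C15 methyl because C5–H and C3–H are held about 60° out of plane in the trans-decalin and C3–H is further deactivated by its oxygen.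

Step 20
Reactants: 28 1β,3β,11-tris(TBSO)-5αH,7αH-12,13-dinoreudesm-4(15)-en-6α-ol
Product: 29 1β,3β-bis(TBSO)-5αH,7αH-12,13-dinoreudesm-4(15)-ene-6α,11-diol
Conditions: HF·pyridine, pyridine, THF, 0 °C
Reagents that add atoms: none
Why: Buffered fluoride cleaves the unhindered primary silyl ether much faster than the two hindered secondary ones (selective desilylation).

Step 21
Reactants: 29 1β,3β-bis(TBSO)-5αH,7αH-12,13-dinoreudesm-4(15)-ene-6α,11-diol
Product: 30 1β,3β-bis(TBSO)-6α-hydroxy-5αH,7αH-12,13-dinoreudesm-4(15)-en-11-al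
Conditions: TEMPO (cat.), PhI(OAc)2, CH2Cl2, rt
Reagents that add atoms: none
Why: The oxoammonium (TEMPO) oxidation selects the primary alcohol over the hindered secondary 6α-alcohol and stops at the aldehyde.

Step 22
Reactants: 30 1β,3β-bis(TBSO)-6α-hydroxy-5αH,7αH-12,13-dinoreudesm-4(15)-en-11-al
Product: 31 1β,3β-bis(TBSO)-5αH,7αH-12-noreudesm-4(15)-en-11(13)-yn-6α-ol (7β-ethynyl)
Conditions: dimethyl (1-diazo-2-oxopropyl)phosphonate, K2CO3, MeOH, 0 °C to rt
Reagents that add atoms: dimethyl (1-diazo-2-oxopropyl)phosphonate CC(=O)C(=[N+]=[N-])P(=O)(OC)OC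
Why: The Seyferth–Gilbert homologation (Ohira–Bestmann variant) converts the aldehyde into the terminal alkyne (C13) under mild carbonate base, and the 7β side chain is already the equatorial, thermodynamic epimer.

Step 23
Reactants: 32 methyl 2-(hydroxymethyl)acrylate
Product: 33 methyl 2-[(TBSO)methyl]acrylate
Conditions: TBSCl, imidazole, CH2Cl2, rt
Reagents that add atoms: tert-butyldimethylsilyl chloride CC(C)(C)[Si](C)(C)Cl
Why: Silyl ether formation protects the primary allylic alcohol of the acyl fragment.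

Step 24
Reactants: 33 methyl 2-[(TBSO)methyl]acrylate
Product: 34 2-[(TBSO)methyl]acrylic acid
Conditions: LiOH, THF–H2O, 0 °C; then 1 M HCl to pH 4
Reagents that add atoms: lithium hydroxide [Li+].[OH-]
Why: Saponification of the methyl ester with cold LiOH leaves the silyl ether intact and gives the free acid.

Step 25
Reactants: 34 2-[(TBSO)methyl]acrylic acid; 31 1β,3β-bis(TBSO)-5αH,7αH-12-noreudesm-4(15)-en-11(13)-yn-6α-ol
Product: 36 1β,3β-bis(TBSO)-5αH,7αH-12-noreudesm-4(15)-en-11(13)-yn-6α-yl 2-[(TBSO)methyl]acrylate, via mixed anhydride 35 (not isolated)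
Conditions: 2,4,6-trichlorobenzoyl chloride, Et3N, THF, rt; then 31, DMAP, toluene, rt to 40 °C
Reagents that add atoms: none
Why: The Yamaguchi esterification acylates the hindered 6α-alcohol, the only free hydroxyl, and because C12 is not yet present no γ-lactone can form.

Step 26
Reactants: 36 1β,3β-bis(TBSO)-5αH,7αH-12-noreudesm-4(15)-en-11(13)-yn-6α-yl 2-[(TBSO)methyl]acrylate
Product: 37 methyl 1β,3β-bis(TBSO)-6α-{2-[(TBSO)methyl]acryloyloxy}-5αH,7αH-eudesma-4(15),11(13)-dien-12-oate
Conditions: Pd(OAc)2 (2 mol %), 2-(diphenylphosphino)pyridine (30 mol %), MeSO3H (cat.), CO (10 bar), MeOH (10 equiv), CH2Cl2, 40 °C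
Reagents that add atoms: carbon monoxide [C-]#[O+]; methanol CO
Why: Palladium-catalysed Markovnikov hydromethoxycarbonylation of a terminal alkyne with the pyridylphosphine system places CO2Me on the inner carbon C11 and gives the 2-substituted acrylate directly, the alkyne binding far better than the 1,1-disubstituted alkenes present.

Step 27
Reactants: 37 methyl 1β,3β-bis(TBSO)-6α-{2-[(TBSO)methyl]acryloyloxy}-5αH,7αH-eudesma-4(15),11(13)-dien-12-oate
Product: 38 methyl 1β,3β-dihydroxy-6α-[2-(hydroxymethyl)acryloyloxy]-5αH,7αH-eudesma-4(15),11(13)-dien-12-oate (CNP0247525.1)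
Conditions: HF·pyridine, THF, 0 °C to rt
Reagents that add atoms: none
Why: Global fluoride desilylation under weakly acidic conditions frees the three alcohols without acyl migration, ester cleavage or conjugate addition to the two acrylates.

Compound list
1 | methyl 3,5-dihydroxybenzoate | COC(=O)c1cc(O)cc(O)c1 | starting material
2 | methyl 3,5-bis(TBSO)benzoate | COC(=O)c1cc(O[Si](C)(C)C(C)(C)C)cc(O[Si](C)(C)C(C)(C)C)c1 | intermediate
3 | methyl 2,6-dibromo-3,5-bis(TBSO)benzoate | COC(=O)c1c(Br)c(O[Si](C)(C)C(C)(C)C)cc(O[Si](C)(C)C(C)(C)C)c1Br | intermediate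
4 | methyl 3,5-bis(TBSO)-2,6-dimethylbenzoate | COC(=O)c1c(C)c(O[Si](C)(C)C(C)(C)C)cc(O[Si](C)(C)C(C)(C)C)c1C | intermediate
5 | [3,5-bis(TBSO)-2,6-dimethylphenyl]methanol | OCc1c(C)c(O[Si](C)(C)C(C)(C)C)cc(O[Si](C)(C)C(C)(C)C)c1C | intermediate
6 | 3,5-bis(TBSO)-2,6-dimethylbenzyl bromide | BrCc1c(C)c(O[Si](C)(C)C(C)(C)C)cc(O[Si](C)(C)C(C)(C)C)c1C | intermediate
7 | methyl (triphenylphosphoranylidene)acetate | COC(=O)C=P(c1ccccc1)(c1ccccc1)c1ccccc1 | starting material
8 | {1-methoxy-1-oxo-3-[3,5-bis(TBSO)-2,6-dimethylphenyl]propan-2-yl}triphenylphosphonium bromide | COC(=O)C(Cc1c(C)c(O[Si](C)(C)C(C)(C)C)cc(O[Si](C)(C)C(C)(C)C)c1C)[P+](c1ccccc1)(c1ccccc1)c1ccccc1.[Br-] | intermediate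
9 | methyl 3-[3,5-bis(TBSO)-2,6-dimethylphenyl]-2-(triphenylphosphoranylidene)propanoate | COC(=O)C(Cc1c(C)c(O[Si](C)(C)C(C)(C)C)cc(O[Si](C)(C)C(C)(C)C)c1C)=P(c1ccccc1)(c1ccccc1)c1ccccc1 | intermediate
10 | allyl methyl carbonate | C=CCOC(=O)OC | starting material
11 | methyl (1,2,4-trioxolan-3-yl)methyl carbonate | COC(=O)OCC1OCOO1 | intermediate
12 | 2-oxoethyl methyl carbonate | COC(=O)OCC=O | intermediate
13 | methyl (E)-2-{[3,5-bis(TBSO)-2,6-dimethylphenyl]methyl}-4-(methoxycarbonyloxy)but-2-enoate | COC(=O)OC/C=C(\Cc1c(C)c(O[Si](C)(C)C(C)(C)C)cc(O[Si](C)(C)C(C)(C)C)c1C)C(=O)OC | intermediate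
14 | methyl (E)-2-[(3,5-dihydroxy-2,6-dimethylphenyl)methyl]-4-(methoxycarbonyloxy)but-2-enoate | COC(=O)OC/C=C(\Cc1c(C)c(O)cc(O)c1C)C(=O)OC | intermediate
15 | methyl (10R)-1,3-dioxo-12,13-dinoreudesma-4,7-dien-11-oate | C1C2=C(C)C(=O)CC(=O)[C@]2(C)CC=C1C(=O)OC | intermediate
16 | methyl 1,3-dioxo-7αH-12,13-dinoreudesm-4-en-11-oate | C1C2=C(C)C(=O)CC(=O)[C@]2(C)CC[C@H]1C(=O)OC | intermediate
17 | methyl 3-methoxy-1-oxo-7αH-12,13-dinoreudesma-2,4-dien-11-oate | C1C2=C(C)C(OC)=CC(=O)[C@]2(C)CC[C@H]1C(=O)OC | intermediate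
18 | 3-methoxy-7αH-12,13-dinoreudesma-2,4-diene-1β,11-diol | C1C2=C(C)C(OC)=C[C@@H](O)[C@]2(C)CC[C@H]1CO | intermediate
19 | 1β,11-bis(TBSO)-3-methoxy-7αH-12,13-dinoreudesma-2,4-diene | C1C2=C(C)C(OC)=C[C@@H](O[Si](C)(C)C(C)(C)C)[C@]2(C)CC[C@H]1CO[Si](C)(C)C(C)(C)C | intermediate
20 | 1β,11-bis(TBSO)-7αH-12,13-dinoreudesm-4-en-3-one | C1C2=C(C)C(=O)C[C@@H](O[Si](C)(C)C(C)(C)C)[C@]2(C)CC[C@H]1CO[Si](C)(C)C(C)(C)C | intermediate
21 | 1β,11-bis(TBSO)-3-(TMSO)-7αH-12,13-dinoreudesma-3,5-diene | C1=C2C(C)=C(O[Si](C)(C)C)C[C@@H](O[Si](C)(C)C(C)(C)C)[C@]2(C)CC[C@H]1CO[Si](C)(C)C(C)(C)C | intermediate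
22 | lithium 3,5-dienolate of 20 | C1=C2C(C)=C([O-])C[C@@H](O[Si](C)(C)C(C)(C)C)[C@]2(C)CC[C@H]1CO[Si](C)(C)C(C)(C)C.[Li+] | intermediate
23 | 1β,11-bis(TBSO)-4α-(phenylseleno)-7αH-12,13-dinoreudesm-5-en-3-one | C1=C2[C@](C)([Se]c3ccccc3)C(=O)C[C@@H](O[Si](C)(C)C(C)(C)C)[C@]2(C)CC[C@H]1CO[Si](C)(C)C(C)(C)C | intermediate
24 | 1β,11-bis(TBSO)-4α-(phenylseleno)-7αH-12,13-dinoreudesm-5-en-3β-ol | C1=C2[C@](C)([Se]c3ccccc3)[C@@H](O)C[C@@H](O[Si](C)(C)C(C)(C)C)[C@]2(C)CC[C@H]1CO[Si](C)(C)C(C)(C)C | intermediate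
25 | 1β,3β,11-tris(TBSO)-4α-(phenylseleno)-7αH-12,13-dinoreudesm-5-ene | C1=C2[C@](C)([Se]c3ccccc3)[C@@H](O[Si](C)(C)C(C)(C)C)C[C@@H](O[Si](C)(C)C(C)(C)C)[C@]2(C)CC[C@H]1CO[Si](C)(C)C(C)(C)C | intermediate
26 | 6α-boryl-1β,3β,11-tris(TBSO)-4α-(phenylseleno)-5αH,7αH-12,13-dinoreudesmane | B[C@@H]1[C@H]2[C@](C)([Se]c3ccccc3)[C@@H](O[Si](C)(C)C(C)(C)C)C[C@@H](O[Si](C)(C)C(C)(C)C)[C@]2(C)CC[C@H]1CO[Si](C)(C)C(C)(C)C | intermediate
27 | 1β,3β,11-tris(TBSO)-4α-(phenylseleninyl)-5αH,7αH-12,13-dinoreudesman-6α-ol | O[C@@H]1[C@H]2[C@](C)([Se](=O)c3ccccc3)[C@@H](O[Si](C)(C)C(C)(C)C)C[C@@H](O[Si](C)(C)C(C)(C)C)[C@]2(C)CC[C@H]1CO[Si](C)(C)C(C)(C)C | intermediate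
28 | 1β,3β,11-tris(TBSO)-5αH,7αH-12,13-dinoreudesm-4(15)-en-6α-ol | O[C@@H]1[C@H]2C(=C)[C@@H](O[Si](C)(C)C(C)(C)C)C[C@@H](O[Si](C)(C)C(C)(C)C)[C@]2(C)CC[C@H]1CO[Si](C)(C)C(C)(C)C | intermediate
29 | 1β,3β-bis(TBSO)-5αH,7αH-12,13-dinoreudesm-4(15)-ene-6α,11-diol | O[C@@H]1[C@H]2C(=C)[C@@H](O[Si](C)(C)C(C)(C)C)C[C@@H](O[Si](C)(C)C(C)(C)C)[C@]2(C)CC[C@H]1CO | intermediate
30 | 1β,3β-bis(TBSO)-6α-hydroxy-5αH,7αH-12,13-dinoreudesm-4(15)-en-11-al | O[C@@H]1[C@H]2C(=C)[C@@H](O[Si](C)(C)C(C)(C)C)C[C@@H](O[Si](C)(C)C(C)(C)C)[C@]2(C)CC[C@H]1C=O | intermediate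
31 | 1β,3β-bis(TBSO)-5αH,7αH-12-noreudesm-4(15)-en-11(13)-yn-6α-ol | O[C@@H]1[C@H]2C(=C)[C@@H](O[Si](C)(C)C(C)(C)C)C[C@@H](O[Si](C)(C)C(C)(C)C)[C@]2(C)CC[C@H]1C#C | intermediate
32 | methyl 2-(hydroxymethyl)acrylate | C=C(CO)C(=O)OC | starting material
33 | methyl 2-[(TBSO)methyl]acrylate | C=C(CO[Si](C)(C)C(C)(C)C)C(=O)OC | intermediate
34 | 2-[(TBSO)methyl]acrylic acid | C=C(CO[Si](C)(C)C(C)(C)C)C(=O)O | intermediate
35 | 2-[(TBSO)methyl]acrylic 2,4,6-trichlorobenzoic anhydride | C=C(CO[Si](C)(C)C(C)(C)C)C(=O)OC(=O)c1c(Cl)cc(Cl)cc1Cl | intermediate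
36 | 1β,3β-bis(TBSO)-5αH,7αH-12-noreudesm-4(15)-en-11(13)-yn-6α-yl 2-[(TBSO)methyl]acrylate | C=C(CO[Si](C)(C)C(C)(C)C)C(=O)O[C@@H]1[C@H]2C(=C)[C@@H](O[Si](C)(C)C(C)(C)C)C[C@@H](O[Si](C)(C)C(C)(C)C)[C@]2(C)CC[C@H]1C#C | intermediate
37 | methyl 1β,3β-bis(TBSO)-6α-{2-[(TBSO)methyl]acryloyloxy}-5αH,7αH-eudesma-4(15),11(13)-dien-12-oate | C=C(CO[Si](C)(C)C(C)(C)C)C(=O)O[C@@H]1[C@H]2C(=C)[C@@H](O[Si](C)(C)C(C)(C)C)C[C@@H](O[Si](C)(C)C(C)(C)C)[C@]2(C)CC[C@H]1C(=C)C(=O)OC | intermediate
38 | methyl 1β,3β-dihydroxy-6α-[2-(hydroxymethyl)acryloyloxy]-5αH,7αH-eudesma-4(15),11(13)-dien-12-oate | C=C(CO)C(=O)O[C@@H]1[C@H]2C(=C)[C@@H](O)C[C@@H](O)[C@]2(C)CC[C@H]1C(=C)C(=O)OC | target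

Total step count: 27. Longest linear sequence: 24 (steps 1–6, 8–22, 25–27).

Steps most likely to fail

1. Step 10.
What may go wrong: the endo closure onto the allyl terminus may be slow, so intermolecular O-allylation and oligomerisation, β-hydride loss from the allyl complex, or weak discrimination between the two enantiotopic faces at C10 may take over.
Fallback, from 14 and back at 15: methanolysis of the carbonate (K2CO3, MeOH, 0 °C) gives methyl (E)-2-[(3,5-dihydroxy-2,6-dimethylphenyl)methyl]-4-hydroxybut-2-enoate F1. Chlorination of the allylic alcohol (PPh3, N-chlorosuccinimide, THF, −20 °C), to which phenols are inert, gives methyl (E)-4-chloro-2-[(3,5-dihydroxy-2,6-dimethylphenyl)methyl]but-2-enoate F2. KOt-Bu (2 equiv) in t-BuOH–THF at high dilution closes ring B by intramolecular C-alkylation of the phenolate, a known route to cyclohexadienones, and gives racemic methyl 1,3-dioxo-12,13-dinoreudesma-4,7-dien-11-oate F3. Separation on a chiral stationary phase then delivers 15.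

2. Step 17.
What may go wrong: the selenium electrophile may attack C6 instead of the crowded C4, the tertiary allylic selenide may drift to C6 with return of conjugation, or selenium may be lost to selenolate during the reduction.
Fallback, from 21 and back at 28 (steps 18 and 19 are also bypassed): the dienolate 22, made from 21 as before, is hydroxylated at its α-carbon from the α face with 2-(phenylsulfonyl)-3-phenyloxaziridine (THF, −78 °C) to 1β,11-bis(TBSO)-4α-hydroxy-7αH-12,13-dinoreudesm-5-en-3-one F4, which cannot undergo an allylic shift. NaBH4 (MeOH, 0 °C) gives 1β,11-bis(TBSO)-7αH-12,13-dinoreudesm-5-ene-3β,4α-diol F5. TBSOTf (1 equiv) and 2,6-lutidine silylate only the secondary alcohol to give 1β,3β,11-tris(TBSO)-7αH-12,13-dinoreudesm-5-en-4α-ol F6. BH3·THF followed by H2O2/NaOH, with the borinate of the α-hydroxyl guiding the borane to the α face of a less crowded alkene, gives 1β,3β,11-tris(TBSO)-5αH,7αH-12,13-dinoreudesmane-4α,6α-diol F7. Bis[α,α-bis(trifluoromethyl)benzyloxy]diphenylsulfur (CH2Cl2, −78 °C) dehydrates the tertiary equatorial alcohol, whose only anti-periplanar hydrogens are on C15, and gives 28.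

3. Step 26.
What may go wrong: regiocontrol may erode at the α-branched alkyne, palladium hydride may shift the 4(15)-alkene into the ring once the alkyne is consumed, and the acid co-catalyst may cause premature loss of silyl groups.
Fallback, from 36 and back at 37: hydrosilylation with Et3SiH and [Cp*Ru(MeCN)3]PF6 (CH2Cl2, 0 °C), known to give the 1,1-disubstituted vinylsilane from terminal alkynes, gives 1β,3β-bis(TBSO)-11-(triethylsilyl)-5αH,7αH-12-noreudesma-4(15),11(13)-dien-6α-yl 2-[(TBSO)methyl]acrylate F8. Iododesilylation with N-iodosuccinimide (MeCN, 0 °C) gives 1β,3β-bis(TBSO)-11-iodo-5αH,7αH-12-noreudesma-4(15),11(13)-dien-6α-yl 2-[(TBSO)methyl]acrylate F9. Carbonylation of the vinyl iodide (Pd(PPh3)4, CO 1 atm, MeOH, Et3N, DMF, 40 °C) under basic, hydride-free conditions gives 37.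

Further compounds
F1 | step 10 | methyl (E)-2-[(3,5-dihydroxy-2,6-dimethylphenyl)methyl]-4-hydroxybut-2-enoate | OC/C=C(\Cc1c(C)c(O)cc(O)c1C)C(=O)OC
F2 | step 10 | methyl (E)-4-chloro-2-[(3,5-dihydroxy-2,6-dimethylphenyl)methyl]but-2-enoate | ClC/C=C(\Cc1c(C)c(O)cc(O)c1C)C(=O)OC
F3 | step 10 | racemic methyl 1,3-dioxo-12,13-dinoreudesma-4,7-dien-11-oate | C1C2=C(C)C(=O)CC(=O)C2(C)CC=C1C(=O)OC
F4 | step 17 | 1β,11-bis(TBSO)-4α-hydroxy-7αH-12,13-dinoreudesm-5-en-3-one | C1=C2[C@](C)(O)C(=O)C[C@@H](O[Si](C)(C)C(C)(C)C)[C@]2(C)CC[C@H]1CO[Si](C)(C)C(C)(C)C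
F5 | step 17 | 1β,11-bis(TBSO)-7αH-12,13-dinoreudesm-5-ene-3β,4α-diol | C1=C2[C@](C)(O)[C@@H](O)C[C@@H](O[Si](C)(C)C(C)(C)C)[C@]2(C)CC[C@H]1CO[Si](C)(C)C(C)(C)C
F6 | step 17 | 1β,3β,11-tris(TBSO)-7αH-12,13-dinoreudesm-5-en-4α-ol | C1=C2[C@](C)(O)[C@@H](O[Si](C)(C)C(C)(C)C)C[C@@H](O[Si](C)(C)C(C)(C)C)[C@]2(C)CC[C@H]1CO[Si](C)(C)C(C)(C)C
F7 | step 17 | 1β,3β,11-tris(TBSO)-5αH,7αH-12,13-dinoreudesmane-4α,6α-diol | O[C@@H]1[C@H]2[C@](C)(O)[C@@H](O[Si](C)(C)C(C)(C)C)C[C@@H](O[Si](C)(C)C(C)(C)C)[C@]2(C)CC[C@H]1CO[Si](C)(C)C(C)(C)C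
F8 | step 26 | 1β,3β-bis(TBSO)-11-(triethylsilyl)-5αH,7αH-12-noreudesma-4(15),11(13)-dien-6α-yl 2-[(TBSO)methyl]acrylate | C=C(CO[Si](C)(C)C(C)(C)C)C(=O)O[C@@H]1[C@H]2C(=C)[C@@H](O[Si](C)(C)C(C)(C)C)C[C@@H](O[Si](C)(C)C(C)(C)C)[C@]2(C)CC[C@H]1C(=C)[Si](CC)(CC)CC
F9 | step 26 | 1β,3β-bis(TBSO)-11-iodo-5αH,7αH-12-noreudesma-4(15),11(13)-dien-6α-yl 2-[(TBSO)methyl]acrylate | C=C(CO[Si](C)(C)C(C)(C)C)C(=O)O[C@@H]1[C@H]2C(=C)[C@@H](O[Si](C)(C)C(C)(C)C)C[C@@H](O[Si](C)(C)C(C)(C)C)[C@]2(C)CC[C@H]1C(=C)I
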